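The readings were generated by integration from invented constants, and the scatter is random.

Late in a dosed flask the thing to judge is how the monomer in chains stands against the over-reaction product, and the next run is chosen on that ratio.

| flask | free monomer | protic impurity | initiator | temperature | remark | time |
|---|---|---|---|---|---|---|
| violet | 1.5 M (fed, over 80 min) | 0.15 M | 13 mM | 25 °C | run made earlier; the fed solution adds 0.25 times the starting volume |  |
| north-east | 1.5 M (fed, over 80 min) | 0.150 M | 8.8 mM | 25 °C | the fed solution adds 0.25 times the starting volume | 2.0 h |
| north | 1.5 M (fed, over 80 min) | 0.150 M | 8.8 mM | −5 °C | the fed solution adds 0.25 times the starting volume | 2.0 h |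
| south-west | 1.5 M (fed, over 80 min) | 0.150 M | 8.8 mM | 85 °C | the fed solution adds 0.25 times the starting volume | 2.0 h |
| north-west | 1.5 M (fed, over 80 min) | 0.150 M | 8.8 mM | 55 °C | the fed solution adds 0.25 times the starting volume | 2.0 h |

violet run (percent of the free monomer charged)

| time / min | monomer in chains / % | over-reaction product / % |
|---|---|---|
| 3.00 | 0.1 | 0 |
| 8.00 | 0.3 | 0 |
| 15.0 | 2.1 | 0.5 |
| 25.0 | 7.4 | 0 |

(each reading ± 0.5 percentage points)

- every charge counts on the volume at the start, and the solution that is fed holds the whole dose
- the earlier runs do not show what temperature does; that part of a forecast is a guess
- percentages count the whole charge, also what has not yet gone in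
- no earlier run changes the charge of initiator; that part of a forecast is a guess

- the best flask by share of monomer in chains in all that became monomer in chains or over-reaction product; "all alike" if 1.5 percentage points covers them all (north-east / north / south-west / north-west / all alike)
- share of monomer in chains in all that became monomer in chains or over-reaction product, north-east
- share of monomer in chains in all that became monomer in chains or over-reaction product, north
- share of monomer in chains in all that became monomer in chains or over-reaction product, south-west
- share of monomer in chains in all that became monomer in chains or over-reaction product, north-west

A share near its top hides the ratio, so the reckoning goes to logarithms. The over-reaction index is the common logarithm of [over-reaction product]/[monomer in chains], the log-odds of the over-reaction share and so the log-odds of the selectivity with its sign turned, and each whole unit is one power of ten in that ratio.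

In the violet run at 25.0 min, the over-reaction product reads 0% with a scatter of 0.5 percentage points. Two standard deviations, 1 point, therefore serve as a ceiling against the 7.4% in chains, and the index there is at most −0.869. If over-reaction is a first-order loss of chains, the ratio grows roughly with the time the chains have stood. Going from 25.0 min to 2.0 h then adds the logarithm of the time ratio, 0.681. The result, −0.188, is the late ceiling: the highest index that the violet readings allow at 25 °C by this reckoning.

My own floor for the share in north-east is thus 60.7%, though that flask holds 8.8 mM of initiator against the 13 mM of the violet run, and what this change does is a guess. The decision follows from this. North-east is run first as the test of the ceiling, and the dose and the protic impurity stay as charged. Temperature is the setting to try, and the earlier runs give no figure for it.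

The forecast names north, with 92% for north-east, 96% for north, 86% for north-west and 76% for south-west: “Side reactions usually have the higher activation energy, so cold should favour chains and heat should erode the share.” My reckoning gives a floor for north-east, not the forecast's number.

The best flask is north, and the shares are 84.7% in north-east, 99.8% in north, 3.62% in north-west and 0% in south-west.

    initiator → 2 initiating radical (k = 6.32 × 10⁻⁴ min⁻¹, Ea = 100 kJ mol⁻¹)
    free monomer + initiating radical → growing radical + monomer in chains (k = 1.33 × 10⁵ M⁻¹ s⁻¹, Ea = 15.0 kJ mol⁻¹)
    free monomer + growing radical → monomer in chains + growing radical, rate k3*[growing radical]*[free monomer] (k = 10100 M⁻¹ s⁻¹, Ea = 10.0 kJ mol⁻¹)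
    2 growing radical → dead chain (k = 9.30 × 10⁷ M⁻¹ s⁻¹, Ea = 17.0 kJ mol⁻¹)
    free monomer ⇌ dormant form (K = 0.689, k = 0.00356 min⁻¹, Ea = 105 kJ mol⁻¹, ΔH = −58.0 kJ mol⁻¹)
    monomer in chains → over-reaction product (k = 0.00314 min⁻¹, Ea = 91.0 kJ mol⁻¹)
    protic impurity + free monomer → quenched substrate (k = 0.0249 M⁻¹ min⁻¹, Ea = 58.0 kJ mol⁻¹)
    (constants at 25 °C)

North-east ends at index −0.742, below the late ceiling of −0.188, while north-west ends at 1.43, above it by 1.62. The neighbouring flask is south-west repeated at 60 °C. Carrying the step from north-east to north-west onward at the same rise per degree gives index 1.79, which is a share of 1.60%. The neighbouring flask itself stands at index 1.74, with 73.9% over-reaction product against 1.34% monomer in chains at 2.00 h, a share of 1.78%.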